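## Structural features

The target is a daucane (hydroazulene) sesquiterpenoid ester: a cyclopentane (C1–C5) trans-fused through C1 and C5 to a cycloheptene (C1, C5–C10) whose only alkene is C8(CH3)=C9, with a 4-methoxybenzoate on the C6 oxygen. The numbering used throughout is: C1 the methyl-bearing fusion carbon, C2 and C3 the ring methylenes, C4 the isopropyl carbinol, C5 the fusion CH, C6 the ester carbon, C7 a methylene, C10 the allylic carbinol. The five stereocentres C10–C1–C5(–C4)–C6 are contiguous; C1 is quaternary and C4 is a fully substituted carbinol, and both flank C5. In the usual drawing the C1 methyl and the C4 hydroxyl are β, while H5, the C6 oxygen and the C10 hydroxyl are α, i.e. (1S,4R,5S,6S,10R) in this numbering and (3R,3aS,4S,8R,8aS) in azulene numbering. The fragile elements are the tertiary C4 alcohol (dehydration), the secondary allylic, neopentyl C10 alcohol (ionisation, allylic transposition), the electron-rich aryl ester (base-labile, able to migrate) and the trisubstituted alkene. The real difficulty is to raise the quaternary C1 with defined configuration next to the C10 carbinol while the seven-membered ring is closed, and then to put H5 and O6 on the face opposite the angular methyl group. The key step exploits the fact that C6 and C10 both carry α-oxygen and are joined by C7–C8(CH3)=C9: a single oxygen can hold both carbons in a six-membered 3,6-dihydro-2H-pyran. In that ring C10 is an allylic O–CH2 that can be metalated, and C6 is an ether carbon attached to a C5=C1 cyclopentene, which is the array needed for a [2,3] shift that hands C10 to C1. The C4 carbinol with its isopropyl group, C1–C6 and the C1 methyl map onto (S)-terpinen-4-ol.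

## Logic of the disconnections

**22 ⇒ 21 (O4–Si and O10–Si).** The free tertiary and allylic alcohols are the most fragile groups, so they are unmasked last. The demand is a fluoride source mild enough to spare the aryl ester.

**21 ⇒ 19 + 20 (acyl C–O bond at O6).** The ester is base-sensitive and is therefore made as late as possible; this removes the aromatic part. The demand is that O6 be the only acylable oxygen, so O10 must be protected and O4 must be a tertiary silyl ether.

**19 ⇒ 17 (C6–O and C5–H).** H5 and O6 are cis, so both can come from one syn addition to a C5=C6 alkene. Two stereocentres disappear and a 5,8-diene remains. The demand is attack on the α face and on C5=C6 in preference to C8=C9.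

**17 ⇒ 16 (O10–Si).** The C10 hydroxyl is capped so that acylation later finds only O6 and so that its bulk crowds C9. The demand is silylation of a neopentyl alcohol, hence a silyl triflate.

**16 ⇒ 13 (C1–C10 cut, C6–O re-formed, alkene returned to C1=C5).** This is the strategic cut. The seven-membered carbocycle, the quaternary C1 and the C10 carbinol are all traced back to the single stereocentre C6 of a six-membered allyl ether. The demands are metalation at C10 only, a [2,3] shift in preference to [1,2] and [1,4] shifts, and the (S) configuration at C6.

**13 ⇒ 12 (C8=C9).** A trisubstituted alkene in a six-membered ring is a ring-closing-metathesis retron, which leads to an acyclic diallyl ether. The catalyst must ignore the tetrasubstituted cyclopentene alkene. A one-step [4+2] union of 6 with isoprene would reach 13 directly. It is not used because it would leave C6, the centre that decides C1 and C10, to weak substrate control and would expose the tertiary allylic silyl ether to acid.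

**12 ⇒ 9 + 10 (O–C10).** Cutting the allyl ether bond gives a secondary carbinol and an allyl donor. The demand is etherification without a free alkoxide next to the O4 silyl group.

**9 ⇒ 6 + 7 (C6–C7).** Cutting here lets a chiral reagent set C6 and simplifies to an aldehyde. The demand is reagent-controlled 1,2-addition to a hindered enal.

**6 ⇒ 4 (C1=C5).** This is an aldol-condensation retron that opens the cyclopentene to a keto aldehyde. The demand is that the aldehyde α-carbon, not the ketone, act as nucleophile, and that the β-silyloxy group not be eliminated.

**4 ⇒ 2 ⇒ 1 (the two carbonyl carbons rejoined as C=C; O–Si).** This ozonolysis retron leads to the chiral-pool cyclohexenol. The hydroxyl must be silylated before cleavage so that the β-oxy aldehyde cannot undergo retro-aldol cleavage.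

## Other disconnections considered

Alternative 1: The cut removes C1–C10 and C5–C6 together as a cyclobutane and later breaks C6–C10, so the seven-membered ring appears as a cyclopentane fused to a four-membered ring. In the forward sense, irradiation of 2-mesyloxy-3-methylcyclopentenone A1 with silyl enol ether A2 should give the head-to-tail cis-anti-cis photoadduct A3. Fluoride would then trigger a Grob fragmentation (O10 pushes, C6–C10 breaks, mesylate leaves C5) to the enedione A4.
- In its favour: two simple partners; the quaternary C1 and the seven-membered ring arise in two steps, fewer than the seven needed here to reach 16. Photocycloaddition followed by fragmentation is an established sequence, so on mechanistic security this alternative is the better of the two.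
- Against it here: A3 is racemic unless an enantioselective variant is found, and the regio- and facial outcome with a 2-sulfonyloxy enone is uncertain. A4 keeps only C1 as a useful stereocentre. C4 (isopropyl addition to an enone carbonyl), C10 (reduction to the α-alcohol against the bias of the angular methyl) and C8=C9 (from a saturated methine) must all be made afterwards.
- Comparison: 16 already holds C1, C4 and C10, with C4 from the chiral pool. The alternative is shorter to the bicycle but probably longer overall. Both plans face the same C5=C6 functionalisation at the end, so they are equal on that point.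

Alternative 2: The cut runs through C1–C2 and C4–C5 of a cyclohexene that contains one carbon too many (the future isopropyl carbon). In the forward sense, enal A5 and isoprene A6 under a chiral oxazaborolidinium salt should give cyclohexene A7, with the quaternary C1 and C5 trans.
- In its favour: the step is catalytic, enantioselective, available in either enantiomeric series and well precedented, so it is better than the chosen plan on precedent and independent of a chiral-pool material. It also sets C5 together with C1, whereas the chosen plan sets C5 only in the hydroboration, its least secure stereochemical step.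
- Against it here: the cyclohexene must be cleaved and re-closed by aldol condensation to a cyclopentene, and the acetyl group left behind must be turned into the C4 carbinol and its isopropyl group. The seven-membered ring is not addressed at all: C7–C9 have to be attached to the formyl and silyloxymethyl arms and the ring closed separately. C6 and C10 need separate stereocontrol next to the quaternary centre.
- Comparison: the chosen plan gains the seven-membered ring, C1 and C10 in one step from a precursor made in six, so it is clearly ahead in step economy and in how much structure the key step delivers.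

Alternative 3: The cut removes C1–C5 and C6–C7, a [5+2] retron that covers both rings. In the forward sense, [Rh(CO)2Cl]2 should open the siloxycyclopropane of enyne A8 and the metallacycle should take up the tethered alkyne to give bicycle A9, with C5=C6 and a C9 silyl enol ether.
- In its favour: both rings and the quaternary C1 form in one catalytic step of a known reaction class, so it is better than the chosen plan in ring-forming economy and precedent. The enol ether is a handle for C10 oxygenation and for C8=C9, and C5=C6 arrives exactly where the chosen plan has it, so the two are equal on the endgame problem.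
- Against it here: A8 needs the tertiary propargylic C4 carbinol as a single enantiomer and a trisubstituted alkene carrying the siloxycyclopropane, which is a longer and less certain substrate synthesis than six steps from a terpene. Bond formation at a fully substituted alkene terminus is demanding. C1 is induced only by the remote C4 substituents through the tether, less directly than by the C6-to-C1 transfer. C10–OH must still be introduced with α selectivity and the C9 oxygen removed.
- Comparison: mechanistically safer and more convergent, but weaker in stereochemical logic and probably no shorter overall.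

Key step: step 7

Remark (assumption on the chemistry): α and β refer to the usual drawing with the C1 methyl group β. Commercial (S)-(+)-terpinen-4-ol is taken as enantiomerically pure; its carbinol centre is carried unchanged and becomes (4R) in 22 only through a change of substituent priorities.

Remark on the structures: the configurations used for 13 [(2S) at the pyran carbon, (5R) at the silyloxy carbon] and for 16 [(1S,4R,10R)] were derived from 22 and agree with a suprafacial shift. Because the rearrangement turns a six-membered ether into a seven-membered carbocycle, it is treated here as a ring transposition rather than a contraction.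

## Route

Step 1
Reactants: 1 (S)-terpinen-4-ol
Product: 2 (S)-terpinen-4-ol triethylsilyl ether
Conditions: TESOTf, 2,6-lutidine, CH2Cl2, −78 → 0 °C
Reagents that add atoms: triethylsilyl trifluoromethanesulfonate, CC[Si](CC)(CC)OS(=O)(=O)C(F)(F)F
Why: Silyl triflate silylation is the standard way to cap a hindered tertiary alcohol; the C–O bond is not touched, so the (S) centre is retained, and the ether blocks retro-aldol cleavage once the ring is opened.

Step 2
Reactants: 2 (S)-terpinen-4-ol triethylsilyl ether
Product: 4 (3S)-6-oxo-3-(propan-2-yl)-3-(triethylsilyloxy)heptanal, via secondary ozonide 3 (not isolated)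
Conditions: O3, CH2Cl2, −78 °C; then PPh3, −78 °C → rt
Reagents that add atoms: ozone, [O-][O+]=O
Why: Criegee ozonolysis of the only alkene; the trisubstituted C=C gives the methyl ketone and the aldehyde after reduction of ozonide 3, and the silyl ether and the quaternary centre are inert to ozone at −78 °C.

Step 3
Reactants: 4 (3S)-6-oxo-3-(propan-2-yl)-3-(triethylsilyloxy)heptanal
Product: 6 (5R)-2-methyl-5-(propan-2-yl)-5-(triethylsilyloxy)cyclopent-1-ene-1-carbaldehyde, via cyclic aldol 5 (not isolated)
Conditions: piperidine (20 mol %), AcOH (20 mol %), toluene, 60 °C
Reagents that add atoms: none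
Why: Amine-catalysed intramolecular aldol condensation: the secondary amine condenses far faster with the aldehyde than with the methyl ketone, so the aldehyde enamine closes the ring onto the ketone (5-enolexo-exo-trig) and dehydration gives the formylcyclopentene, not the acetylcyclopentene that hydroxide would give. The buffered, weakly basic medium and the fast ring closure are relied on to outrun β-elimination of the silyloxy group; no stereocentre is formed or touched.

Step 4
Reactants: 6 (5R)-2-methyl-5-(propan-2-yl)-5-(triethylsilyloxy)cyclopent-1-ene-1-carbaldehyde; 7 2-methylallylmagnesium chloride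
Product: 9 (1S)-3-methyl-1-[(5R)-2-methyl-5-(propan-2-yl)-5-(triethylsilyloxy)cyclopent-1-en-1-yl]but-3-en-1-ol, via borinate 8 (not isolated)
Conditions: 7, (−)-Ipc2BOMe, Et2O, −78 °C → rt; then 6, −78 °C; NaBO3·4H2O, THF/H2O, rt
Reagents that add atoms: none
Why: Brown asymmetric allylboration through a closed chair (Zimmerman–Traxler) transition state gives clean 1,2-addition to the enal. The isopinocampheyl groups of the (+)-α-pinene series should direct the 2-methylallyl group to the Si face of the aldehyde, which sets C6 as (S) under reagent control and overrides the weak bias of the C4 centre. Perborate work-up releases the alcohol from borinate 8 without touching the silyl ether.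

Step 5
Reactants: 9 (1S)-3-methyl-1-[(5R)-2-methyl-5-(propan-2-yl)-5-(triethylsilyloxy)cyclopent-1-en-1-yl]but-3-en-1-ol; 10 allyl acetate
Product: 12 O-allyl ether of 9, via zinc alkoxide 11 (not isolated)
Conditions: Et2Zn (0.55 equiv), THF, 0 °C → rt; then 10, Pd(PPh3)4 (5 mol %), rt
Reagents that add atoms: none
Why: Tsuji–Trost allylic etherification of a zinc alkoxide: the covalent zinc alkoxide 11 attacks the π-allylpalladium complex formed from allyl acetate, so no free alkali alkoxide is present that could pull the neighbouring tertiary silyl group across to O6. The C6–O bond is not broken, so the (S) configuration is kept.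

Step 6
Reactants: 12 O-allyl ether of 9
Product: 13 (2S)-4-methyl-2-[(5R)-2-methyl-5-(propan-2-yl)-5-(triethylsilyloxy)cyclopent-1-en-1-yl]-3,6-dihydro-2H-pyran
Conditions: second-generation Grubbs catalyst (H2IMes)(PCy3)Cl2Ru=CHPh (5 mol %), CH2Cl2, 40 °C
Reagents that add atoms: none
Why: Ring-closing metathesis between the monosubstituted allyl ether alkene and the 1,1-disubstituted methallyl alkene closes the six-membered ring with the trisubstituted C8=C9 alkene and loss of ethene; the tetrasubstituted cyclopentene alkene is inert to the ruthenium carbene, and no stereocentre is affected.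

Step 7
Reactants: 13 (2S)-4-methyl-2-[(5R)-2-methyl-5-(propan-2-yl)-5-(triethylsilyloxy)cyclopent-1-en-1-yl]-3,6-dihydro-2H-pyran
Product: 16 (1S,4R,10R)-4-(triethylsilyloxy)dauca-5,8-dien-10-ol, via allyllithium 14 (not isolated), via lithium alkoxide 15 (not isolated)
Conditions: s-BuLi (1.3 equiv), THF, −78 → −40 °C; then aq. NH4Cl
Reagents that add atoms: none
Why: Proposed new method: s-BuLi should remove a C10 proton, which is both allylic and α to oxygen on an unhindered methylene (the only other such C–H, at C6, is tertiary, lies beside the quaternary C4 and would push charge onto the fully substituted C1), to give the α-oxyallyllithium 14, whose carbanion carbon can reach C1 through a five-membered envelope C10–O–C6–C5=C1; the suprafacial [2,3]-Wittig shift then forms C1–C10, breaks C6–O and moves the alkene to C5=C6, and the closest known reaction types are the [2,3]-Wittig ring contractions of large-ring diallyl ethers and the [2,3]-shifts of cyclic allyloxonium ylides. The seven-membered carbocycle (C1, C5, C6, C7, C8, C9, C10) closes by this sigmatropic bond formation, formally a 7-endo-trig attack of C10 on C1=C5, through a transition state shaped like an 8-oxabicyclo[3.2.1]octa-2,6-diene in which the cyclopentenyl group on C6 and the reacting lobe on C10 are both axial on the side of the ring oxygen. C1 is controlled by C6: the ring holds C7 cis to C1, so with (S)-C6 the oxygen, and with it C10, lies on the α face of the cyclopentene and the methyl group is pushed to the β face. C10 is controlled by the same bicyclic geometry, since the planar allyl anion can bond to C1 only through the lobe that leaves its oxygen outside the new ring on the α side. The selectivities needed are C10 over C6 metalation and [2,3] over [1,2] or [1,4] migration of C6; the first rests on the acidity and accessibility just described, the second on the low temperature and on the concerted path being within geometric reach, whereas the competing shifts require homolysis of the C6–O bond. The C4 silyl ether cannot reach either anion, and alkoxide 15 is protonated on work-up.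

Step 8
Reactants: 16 (1S,4R,10R)-4-(triethylsilyloxy)dauca-5,8-dien-10-ol
Product: 17 (1S,4R,10R)-10-(tert-butyldimethylsilyloxy)-4-(triethylsilyloxy)dauca-5,8-diene
Conditions: TBSOTf, 2,6-lutidine, CH2Cl2, −78 → 0 °C
Reagents that add atoms: tert-butyldimethylsilyl trifluoromethanesulfonate, CC(C)(C)[Si](C)(C)OS(=O)(=O)C(F)(F)F
Why: Silyl triflate silylation of the hindered neopentyl allylic alcohol with retention at C10; the tert-butyldimethylsilyl group leaves O6 as the only oxygen to be acylated later and crowds C9, the carbon that would have to take boron if C8=C9 reacted.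

Step 9
Reactants: 17 (1S,4R,10R)-10-(tert-butyldimethylsilyloxy)-4-(triethylsilyloxy)dauca-5,8-diene
Product: 19 (1S,4R,5S,6S,10R)-10-(tert-butyldimethylsilyloxy)-4-(triethylsilyloxy)dauc-8-en-6-ol, via alkylborane 18 (not isolated)
Conditions: BH3·THF (3 equiv), THF, 0 °C → rt; then 3 M NaOH, 30% H2O2, 0 °C → rt
Reagents that add atoms: hydrogen peroxide, OO
Why: Hydroboration–oxidation: boron should add to C6, the only CH of the C5=C6 alkene, with syn delivery of hydrogen to C5, and the C–B bond is oxidised with retention, so attack on the α face gives 5α-H and 6α-OH together. The α face is expected to be preferred because the β face carries the angular C1 methyl and the C4 silyloxy group (the bias that makes Δ5-steroids give 5α,6α products), while C8=C9 would have to take boron at C9 beside the C10 silyl ether; neither selectivity is secure (see the uncertain steps).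

Step 10
Reactants: 19 (1S,4R,5S,6S,10R)-10-(tert-butyldimethylsilyloxy)-4-(triethylsilyloxy)dauc-8-en-6-ol; 20 4-methoxybenzoyl chloride
Product: 21 (1S,4R,5S,6S,10R)-10-(tert-butyldimethylsilyloxy)-4-(triethylsilyloxy)dauc-8-en-6-yl 4-methoxybenzoate
Conditions: Et3N, DMAP, CH2Cl2, rt → 40 °C
Reagents that add atoms: none
Why: DMAP-catalysed acylation (acylpyridinium transfer) of the only free hydroxyl; the C6–O bond is untouched, so the α configuration is kept, and both silyl ethers are stable to the amine base.

Step 11
Reactants: 21 (1S,4R,5S,6S,10R)-10-(tert-butyldimethylsilyloxy)-4-(triethylsilyloxy)dauc-8-en-6-yl 4-methoxybenzoate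
Product: 22 (3R,3aS,4S,8R,8aS)-3,8-dihydroxy-6,8a-dimethyl-3-(propan-2-yl)-1,2,3,3a,4,5,8,8a-octahydroazulen-4-yl 4-methoxybenzoate
Conditions: HF·pyridine, pyridine, THF, 0 °C → rt
Reagents that add atoms: none
Why: Fluoride-driven cleavage of both Si–O bonds; buffered HF·pyridine is neither basic enough to hydrolyse or move the aryl ester nor acidic enough to ionise the tertiary or the allylic alcohol, and no stereocentre is involved.

## Compound list

1 | (S)-terpinen-4-ol, (1S)-4-methyl-1-(propan-2-yl)cyclohex-3-en-1-ol | CC1=CC[C@](O)(C(C)C)CC1 | starting material
2 | triethylsilyl ether of 1 | CC1=CC[C@](O[Si](CC)(CC)CC)(C(C)C)CC1 | intermediate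
3 | secondary ozonide (1,2,4-trioxolane) of 2, both epimers at the two trioxolane carbons | CC12CC[C@@](O[Si](CC)(CC)CC)(C(C)C)CC(OO1)O2 | intermediate (not isolated)
4 | (3S)-6-oxo-3-(propan-2-yl)-3-(triethylsilyloxy)heptanal | O=CC[C@](O[Si](CC)(CC)CC)(C(C)C)CCC(C)=O | intermediate
5 | cyclic aldol, 2-hydroxy-2-methyl-5-(propan-2-yl)-5-(triethylsilyloxy)cyclopentane-1-carbaldehyde, epimers at the two new centres | O=CC1C(C)(O)CC[C@@]1(O[Si](CC)(CC)CC)C(C)C | intermediate (not isolated)
6 | (5R)-2-methyl-5-(propan-2-yl)-5-(triethylsilyloxy)cyclopent-1-ene-1-carbaldehyde | O=CC1=C(C)CC[C@@]1(O[Si](CC)(CC)CC)C(C)C | intermediate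
7 | 2-methylallylmagnesium chloride | C=C(C)C[Mg]Cl | starting material
8 | diisopinocampheylborinate of 9 | C=C(C)C[C@H](OB([C@@H]1C[C@@H]2C[C@H]([C@H]1C)C2(C)C)[C@@H]1C[C@@H]2C[C@H]([C@H]1C)C2(C)C)C1=C(C)CC[C@@]1(O[Si](CC)(CC)CC)C(C)C | intermediate (not isolated)
9 | (1S)-3-methyl-1-[(5R)-2-methyl-5-(propan-2-yl)-5-(triethylsilyloxy)cyclopent-1-en-1-yl]but-3-en-1-ol | C=C(C)C[C@H](O)C1=C(C)CC[C@@]1(O[Si](CC)(CC)CC)C(C)C | intermediate
10 | allyl acetate (prop-2-en-1-yl acetate) | CC(=O)OCC=C | starting material
11 | zinc bis-alkoxide of 9 | C=C(C)C[C@H](O[Zn]O[C@@H](CC(C)=C)C1=C(C)CC[C@@]1(O[Si](CC)(CC)CC)C(C)C)C1=C(C)CC[C@@]1(O[Si](CC)(CC)CC)C(C)C | intermediate (not isolated)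
12 | O-allyl ether of 9, (1S) at the ether carbon, (R) at the silyloxy carbon | C=CCO[C@@H](CC(C)=C)C1=C(C)CC[C@@]1(O[Si](CC)(CC)CC)C(C)C | intermediate
13 | (2S)-4-methyl-2-[(5R)-2-methyl-5-(propan-2-yl)-5-(triethylsilyloxy)cyclopent-1-en-1-yl]-3,6-dihydro-2H-pyran | CC1=CCO[C@@H](C1)C1=C(C)CC[C@@]1(O[Si](CC)(CC)CC)C(C)C | intermediate
14 | 13 lithiated at the allylic O–CH2 carbon (C10), a delocalised α-oxyallyl anion | CC1=CC([Li])O[C@@H](C1)C1=C(C)CC[C@@]1(O[Si](CC)(CC)CC)C(C)C | intermediate (not isolated)
15 | lithium alkoxide of 16 | CC1=C[C@@H](O[Li])[C@@]2(C)CC[C@@](O[Si](CC)(CC)CC)(C(C)C)C2=CC1 | intermediate (not isolated)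
16 | (1S,4R,10R)-4-(triethylsilyloxy)dauca-5,8-dien-10-ol (1β-methyl, 4β-OSiEt3, 10α-OH; alkenes C5=C6 and C8=C9) | CC1=C[C@@H](O)[C@@]2(C)CC[C@@](O[Si](CC)(CC)CC)(C(C)C)C2=CC1 | intermediate
17 | 10-O-tert-butyldimethylsilyl ether of 16 | CC1=C[C@@H](O[Si](C)(C)C(C)(C)C)[C@@]2(C)CC[C@@](O[Si](CC)(CC)CC)(C(C)C)C2=CC1 | intermediate
18 | C6 alkylborane from 17 (BH2 on C6 and H on C5, both α) | CC1=C[C@@H](O[Si](C)(C)C(C)(C)C)[C@@]2(C)CC[C@@](O[Si](CC)(CC)CC)(C(C)C)[C@@H]2[C@@H](B)C1 | intermediate (not isolated)
19 | (1S,4R,5S,6S,10R)-10-(tert-butyldimethylsilyloxy)-4-(triethylsilyloxy)dauc-8-en-6-ol (5α-H, 6α-OH) | CC1=C[C@@H](O[Si](C)(C)C(C)(C)C)[C@@]2(C)CC[C@@](O[Si](CC)(CC)CC)(C(C)C)[C@@H]2[C@@H](O)C1 | intermediate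
20 | 4-methoxybenzoyl chloride | COc1ccc(C(Cl)=O)cc1 | starting material
21 | 6-O-(4-methoxybenzoate) of 19 | COc1ccc(C(=O)O[C@H]2CC(C)=C[C@@H](O[Si](C)(C)C(C)(C)C)[C@@]3(C)CC[C@@](O[Si](CC)(CC)CC)(C(C)C)[C@H]23)cc1 | intermediate
22 | (3R,3aS,4S,8R,8aS)-3,8-dihydroxy-6,8a-dimethyl-3-(propan-2-yl)-1,2,3,3a,4,5,8,8a-octahydroazulen-4-yl 4-methoxybenzoate | COc1ccc(C(=O)O[C@H]2CC(C)=C[C@@H](O)[C@@]3(C)CC[C@@](O)(C(C)C)[C@H]23)cc1 | target

## Step count and least certain steps

Total step count: 11. Longest linear sequence: 11 steps (1 → 22).

**Step 7 (key step).** The most likely failures are migration of C6 by the [1,2] or [1,4] pathway after homolysis of the C6–O bond (C6 is an allylic carbon and a good migrating radical), eliminative opening of the ether ring by the carbanion, or metalation away from C10. The bridged transition state may also be too strained for a six-membered ether. The fallback uses known chemistry, sets out from 12 and comes back at 16; it exchanges the order of ring closure and rearrangement. Metalation of 12 at the O-allyl methylene (n-BuLi, THF, −78 °C) should start the ordinary acyclic [2,3]-Wittig rearrangement of a bis-allylic ether across O–C6–C5=C1. This gives the (E)-configured trienol, 1-[1-methyl-2-(3-methylbut-3-enylidene)-3-(propan-2-yl)-3-(triethylsilyloxy)cyclopentyl]prop-2-en-1-ol F1. Ring-closing metathesis of its vinyl and methallyl groups (second-generation Grubbs catalyst (H2IMes)(PCy3)Cl2Ru=CHPh, CH2Cl2, 40 °C) would then close the seven-membered ring at C8=C9 and return 16. The price is that C7 is no longer tied cis to C1: only the geometric isomer of F1 shown can cyclise (it necessarily carries the right C1), and C10 may form as a mixture that would need a Mitsunobu inversion after ring closure.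

**Step 9.** The likely failures are poor facial selectivity and competing hydroboration of C8=C9. The α face carries the C4 isopropyl group and C10 with its silyl ether, so it is not clearly the open face, and the very hindered C5=C6 alkene may react no faster than C8=C9. The fallback sets out from 16 and comes back at 22; it delivers silicon from the C10 oxygen, which lies on the α face opposite C6.
- Silylation of 16 with 1,1,3,3-tetramethyldisilazane gives the dimethylsilyl ether F2.
- Pt2[(CH2=CHSiMe2)2O]3 (Karstedt catalyst, toluene, 60 °C) should add Si–H across C5=C6 intramolecularly and syn. Silicon goes to C6 because C5 is fully substituted, giving the oxasilinane F3.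
- Tamao–Fleming oxidation (KF, KHCO3, H2O2, THF/MeOH) with retention gives the 6α,10α-diol F4.
- Acylation with 20 (Et3N, DMAP, CH2Cl2, −20 °C) at the less hindered C6 hydroxyl (C10–OH is neopentyl) gives the 6-ester F5.
- HF·pyridine returns 22.

**Step 4.** The likely failure is incomplete reagent control: a mismatched pairing with the C4 centre, or slow addition to the crowded, conjugated aldehyde, would leave C6 as a mixture, and every later stereocentre depends on C6. The fallback sets out from 6 and comes back at 9; it sets C6 by ketone reduction instead. Addition of 7 without a chiral controller (THF, −78 °C) gives the carbinol as both C6 epimers F6. Dess–Martin periodinane gives the β,γ-unsaturated cyclopentenyl ketone F7. Corey–Bakshi–Shibata reduction [(R)-2-methyl-CBS-oxazaborolidine, BH3·SMe2, −30 °C], with the cyclopentenyl group as the large substituent, should return (S)-configured 9.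

**Step 5.** The likely failures are sluggish attack of the crowded zinc alkoxide on the π-allyl complex and, if a more basic alkoxide has to be used, transfer of the tertiary triethylsilyl group from O4 to O6. The fallback sets out from 9 and comes back at 12. Acylation with allyl chloroformate (pyridine, CH2Cl2, 0 °C) gives the allyl carbonate F8. Pd(PPh3)4 (THF, 60 °C) then extrudes carbon dioxide and recombines the alkoxide with the π-allyl fragment inside the ion pair to give 12.

## Further compounds

F1 | step 7 | (E)-1-[1-methyl-2-(3-methylbut-3-enylidene)-3-(propan-2-yl)-3-(triethylsilyloxy)cyclopentyl]prop-2-en-1-ol, configuration at C1, C4 and C10 as in 16, C7 cis to C1 | C=C[C@@H](O)[C@@]1(C)CC[C@@](O[Si](CC)(CC)CC)(C(C)C)/C1=C/CC(C)=C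
F2 | step 9 | 10-O-dimethylsilyl ether of 16 | CC1=C[C@@H](O[SiH](C)C)[C@@]2(C)CC[C@@](O[Si](CC)(CC)CC)(C(C)C)C2=CC1
F3 | step 9 | cyclic siloxane (1-oxa-2-silacyclohexane bridging O10 and C6 on the α face, 5α-H) | CC1=C[C@H]2O[Si](C)(C)[C@@H](C1)[C@@H]3[C@]2(C)CC[C@@]3(O[Si](CC)(CC)CC)C(C)C
F4 | step 9 | (1S,4R,5S,6S,10R)-4-(triethylsilyloxy)dauc-8-ene-6,10-diol | CC1=C[C@@H](O)[C@@]2(C)CC[C@@](O[Si](CC)(CC)CC)(C(C)C)[C@@H]2[C@@H](O)C1
F5 | step 9 | (1S,4R,5S,6S,10R)-10-hydroxy-4-(triethylsilyloxy)dauc-8-en-6-yl 4-methoxybenzoate | COc1ccc(C(=O)O[C@H]2CC(C)=C[C@@H](O)[C@@]3(C)CC[C@@](O[Si](CC)(CC)CC)(C(C)C)[C@H]23)cc1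
F6 | step 4 | 9 as a mixture of both epimers at the carbinol carbon | C=C(C)CC(O)C1=C(C)CC[C@@]1(O[Si](CC)(CC)CC)C(C)C
F7 | step 4 | 3-methyl-1-[(5R)-2-methyl-5-(propan-2-yl)-5-(triethylsilyloxy)cyclopent-1-en-1-yl]but-3-en-1-one | C=C(C)CC(=O)C1=C(C)CC[C@@]1(O[Si](CC)(CC)CC)C(C)C
F8 | step 5 | allyl carbonate of 9 | C=CCOC(=O)O[C@@H](CC(C)=C)C1=C(C)CC[C@@]1(O[Si](CC)(CC)CC)C(C)C
A1 | alternative 1 | 2-(methanesulfonyloxy)-3-methylcyclopent-2-en-1-one | CC1=C(OS(C)(=O)=O)C(=O)CC1
A2 | alternative 1 | (R)-4-methyl-1-(trimethylsilyloxy)cyclopent-1-ene | C[C@@H]1CC=C(O[Si](C)(C)C)C1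
A3 | alternative 1 | head-to-tail cis-anti-cis photoadduct (cyclobutane C1–C10–C6–C5; C5 mesylate, C10 trimethylsilyl ether, C4 ketone) | O=C1CC[C@]2(C)[C@@]3(O[Si](C)(C)C)C[C@H](C)C[C@H]3[C@]12OS(C)(=O)=O
A4 | alternative 1 | Grob product, bicyclic 5-ene-4,10-dione with quaternary C1 and C8 methine | O=C1CC[C@]2(C)C(=O)C[C@H](C)CC=C12
A5 | alternative 2 | (E)-4-(tert-butyldimethylsilyloxy)-2-methylbut-2-enal | O=C/C(C)=C/CO[Si](C)(C)C(C)(C)C
A6 | alternative 2 | isoprene | C=CC(C)=C
A7 | alternative 2 | trans-6-[(tert-butyldimethylsilyloxy)methyl]-1,4-dimethylcyclohex-3-ene-1-carbaldehyde | O=C[C@@]1(C)CC=C(C)C[C@@H]1CO[Si](C)(C)C(C)(C)C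
A8 | alternative 3 | (E)-enyne with terminal alkyne on the C4 triethylsilyl carbinol and a 1-(tert-butyldimethylsilyloxy)-2-methylcyclopropyl group on the trisubstituted alkene (one cyclopropane diastereomer; its siloxy carbon is lost as a stereocentre in the cycloaddition) | C#C[C@](O[Si](CC)(CC)CC)(C(C)C)CC/C(C)=C/[C@@]1(O[Si](C)(C)C(C)(C)C)C[C@H]1C
A9 | alternative 3 | bicyclic 5-ene with C9 silyl enol ether, quaternary C1 and C4 triethylsilyl ether | C[C@@H]1CC=C2[C@](O[Si](CC)(CC)CC)(C(C)C)CC[C@]2(C)C=C1O[Si](C)(C)C(C)(C)C
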